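**Plan**

- Retrosynthesis first cuts the benzylic CH2 of ring B (the ring with the unsaturated arm) on both sides, aryl C1–CH2 and CH2–N. This releases the arm-free biaryl, formaldehyde and (E)-8-methylnon-6-enamide. The C5'–C5''' biaryl bond is cut next (Suzuki–Miyaura), then the C5–Br bond of 5-bromodihydrocapsaicin.
- Enabling feature: C1 of ring B is para to the C4 hydroxyl of that ring. In the arm-free biaryl this C1–H is the only aromatic C–H ortho or para to a free OH, and both neighbouring carbons (C2, C6) carry hydrogen.
- Forward: dihydrocapsaicin is brominated at C5 and coupled with 2-hydroxy-3-methoxyphenylboronic acid. The second arm is then assembled in one flask from the biaryl, formaldehyde and the primary amide made from (E)-8-methylnon-6-enoic acid. No ring is formed at any stage.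
- Stereochemistry: the target has no stereocentre. The E alkene is bought with the acid and afterwards meets only CDI, ammonia and a catalytic sulfonic acid.

Key step: step 4

Remark: formaldehyde is charged as paraformaldehyde, which releases the monomer in the flask; ring positions use capsaicin locants (C1 benzylic carbon, C3 methoxy, C4 hydroxyl).

**Route**

Step 1
Reactants: 1 dihydrocapsaicin
Product: 2 5-bromodihydrocapsaicin
Conditions: NBS (1.0 equiv), i-Pr2NH (10 mol%), CH2Cl2, 0 °C to rt
Reagents that add atoms: N-bromosuccinimide, O=C1CCC(=O)N1Br
Why: Electrophilic aromatic bromination of a para-blocked phenol, in which the secondary amine turns NBS into an N-bromoamine that hydrogen-bonds to the hydroxyl and delivers bromine to the only free ortho carbon (C5), while the amide and the saturated chain are inert.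

Step 2
Reactants: 2 5-bromodihydrocapsaicin; 3 2-hydroxy-3-methoxyphenylboronic acid (1.5 equiv)
Product: 4 5-(2-hydroxy-3-methoxyphenyl)dihydrocapsaicin
Conditions: Pd(OAc)2 (3 mol%), SPhos (2-dicyclohexylphosphino-2',6'-dimethoxybiphenyl, 6 mol%), K3PO4 (4 equiv), 1,4-dioxane/H2O, degassed, 80 °C
Reagents that add atoms: none
Why: Suzuki–Miyaura cross-coupling, in which zerovalent palladium formed in the flask from Pd(OAc)2 and the bulky electron-rich phosphine should insert into the C–Br bond of the electron-rich bromophenoxide and accept an ortho substituent on each partner, free phenols being compatible with aqueous phosphate base as in couplings of 5-halovanillins.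

Step 3
Reactants: 5 (E)-8-methylnon-6-enoic acid
Product: 7 (E)-8-methylnon-6-enamide, via acyl imidazolide 6 (not isolated)
Conditions: CDI (1,1'-carbonyldiimidazole, 1.2 equiv), THF, rt; then 28% aq. NH3 (excess), 0 °C to rt
Reagents that add atoms: ammonia, N
Why: Amide formation by activation of the acid as its acyl imidazolide followed by aminolysis with ammonia, under near-neutral conditions that leave the E alkene untouched.

Step 4
Reactants: 4 5-(2-hydroxy-3-methoxyphenyl)dihydrocapsaicin; 7 (E)-8-methylnon-6-enamide; 8 formaldehyde (as paraformaldehyde)
Product: 10 6'',7''-dihydro-5',5'''-dicapsaicin, via (E)-N-(hydroxymethyl)-8-methylnon-6-enamide 9 (not isolated)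
Conditions: 7 (1.5 equiv), paraformaldehyde (1.2 equiv CH2O), K2CO3 (5 mol%), 1,4-dioxane, 50 °C; then 4 (1.0 equiv), p-toluenesulfonic acid monohydrate (p-TsOH·H2O, 25 mol%), 50 °C; silica chromatography
Reagents that add atoms: none
Why: Base-catalysed addition of amide 7 to formaldehyde gives the N-hydroxymethyl amide 9, which the sulfonic acid ionises to an N-acyliminium ion; this attacks the ring B carbon para to the hydroxyl of 4 and loss of the ring proton restores the arene, so the aryl–CH2 and CH2–N bonds of the arm are both made in this flask. The closest known reaction type is the Tscherniac–Einhorn amidomethylation of phenols in its three-component form (arene, formaldehyde, primary amide). No ring closes and no stereocentre is created; the E alkene should be carried through because a catalytic sulfonic acid at 50 °C is not expected to protonate an isolated 1,2-disubstituted alkene, and closure of the iminium carbon onto its own alkene would need an eight- or nine-membered ring. The step needs site selectivity, and the substrate supplies it: the attacked carbon is the only aromatic C–H ortho or para to a free hydroxyl and has hydrogen on both neighbours, whereas the other four aromatic C–H are meta to the hydroxyls and the two of them that are para to a methoxy group sit next to the biaryl bond. Making 9 before the phenol is added keeps free formaldehyde away from the arene, and N- or O-amidomethylation of the amide and phenol groups of 4 is reversible under acid, so such detours should drain into the C-alkylated product and not into diarylmethanes. The acid is kept catalytic and mild so that the 4-hydroxybenzyl amide already present on ring A is not ionised and the two acyl arms cannot exchange.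

**Compound list**

1 | dihydrocapsaicin, N-(4-hydroxy-3-methoxybenzyl)-8-methylnonanamide | COc1cc(CNC(=O)CCCCCCC(C)C)ccc1O | starting material
2 | 5-bromodihydrocapsaicin, N-(3-bromo-4-hydroxy-5-methoxybenzyl)-8-methylnonanamide | COc1cc(CNC(=O)CCCCCCC(C)C)cc(Br)c1O | intermediate
3 | 2-hydroxy-3-methoxyphenylboronic acid | COc1cccc(B(O)O)c1O | starting material
4 | 5-(2-hydroxy-3-methoxyphenyl)dihydrocapsaicin, N-[(2',6-dihydroxy-3',5-dimethoxybiphenyl-3-yl)methyl]-8-methylnonanamide | COc1cccc(-c2cc(CNC(=O)CCCCCCC(C)C)cc(OC)c2O)c1O | intermediate
5 | (E)-8-methylnon-6-enoic acid | CC(C)/C=C/CCCCC(=O)O | starting material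
6 | (E)-1-(imidazol-1-yl)-8-methylnon-6-en-1-one (acyl imidazolide, formed in the flask in step 3) | CC(C)/C=C/CCCCC(=O)n1ccnc1 | intermediate
7 | (E)-8-methylnon-6-enamide | CC(C)/C=C/CCCCC(N)=O | intermediate
8 | formaldehyde (charged as paraformaldehyde) | C=O | starting material
9 | (E)-N-(hydroxymethyl)-8-methylnon-6-enamide (formed in the flask in step 4) | CC(C)/C=C/CCCCC(=O)NCO | intermediate
10 | 6'',7''-dihydro-5',5'''-dicapsaicin, (E)-N-[(2,2'-dihydroxy-3,3'-dimethoxy-5'-{[(8-methylnonanoyl)amino]methyl}biphenyl-5-yl)methyl]-8-methylnon-6-enamide | COc1cc(CNC(=O)CCCC/C=C/C(C)C)cc(-c2cc(CNC(=O)CCCCCCC(C)C)cc(OC)c2O)c1O | target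

**Step count**

Total steps: 4. Longest linear sequence: 3 steps (steps 1, 2 and 4); step 3 is a one-step side branch that joins at step 4.

**Steps most likely to fail**

Step 4. The N-acyliminium ion may be captured by the alkene of a second molecule (dihydro-oxazine formation), or the acid may shift the double bond, at a rate that competes with aromatic substitution. Residual formaldehyde may also bridge the two phenols as a cyclic formal, and attack para to a methoxy group is a lesser concern. The fallback sets out from biaryl 4 and runs the electrophilic step with no alkene and no free formaldehyde present. A Tscherniac–Einhorn reaction with N-(hydroxymethyl)phthalimide in CF3CO2H/CH2Cl2 at room temperature should give 5-[2-hydroxy-3-methoxy-5-(phthalimidomethyl)phenyl]dihydrocapsaicin F1. Hydrazinolysis (N2H4·H2O, EtOH, reflux) should free 5-[5-(aminomethyl)-2-hydroxy-3-methoxyphenyl]dihydrocapsaicin F2. N-Acylation of F2 with acid 5 (EDC·HCl, HOBt, i-Pr2NEt, DMF) comes back to the route at target 10.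

Step 2. Protodeboronation of the electron-rich ortho-hydroxy boronic acid may outrun a slow oxidative addition into the bromophenoxide, or the 2-bromophenoxide may bind and stall the palladium. The fallback sets out from bromide 2. O-Benzylation (benzyl bromide, K2CO3, DMF) should give O-benzyl-5-bromodihydrocapsaicin F3, a neutral aryl bromide. Its Suzuki–Miyaura coupling with boronic acid 3 under the catalyst system of step 2 should give 5-(2-hydroxy-3-methoxyphenyl)-O-benzyldihydrocapsaicin F4. Hydrogenolysis (H2, Pd/C, EtOAc/EtOH), harmless because neither alkene nor halogen is present at this stage, comes back to the route at biaryl 4.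

Step 1. Bromination may go in part para to the methoxy group (C6) or twice, giving isomers that are hard to separate. The fallback buys the bromine position instead of making it and bypasses steps 1 and 2. It sets out from boronic acid 3, which is coupled (Suzuki–Miyaura, same catalyst system) with commercial 5-bromovanillin to give 5-(2-hydroxy-3-methoxyphenyl)vanillin F5. Oximation (NH2OH·HCl, NaOAc, EtOH) should give 5-(2-hydroxy-3-methoxyphenyl)vanillin (E)-oxime F6. Reduction (H2, Pd/C, HCl, EtOH) should give 5-(2-hydroxy-3-methoxyphenyl)vanillylamine F7. N-Acylation of F7 with commercial 8-methylnonanoic acid (EDC·HCl, HOBt, i-Pr2NEt, DMF) comes back to the route at biaryl 4.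

**Further compounds**

F1 | step 4 | 5-[2-hydroxy-3-methoxy-5-(phthalimidomethyl)phenyl]dihydrocapsaicin | COc1cc(CN2C(=O)c3ccccc3C2=O)cc(-c4cc(CNC(=O)CCCCCCC(C)C)cc(OC)c4O)c1O
F2 | step 4 | 5-[5-(aminomethyl)-2-hydroxy-3-methoxyphenyl]dihydrocapsaicin | COc1cc(CN)cc(-c2cc(CNC(=O)CCCCCCC(C)C)cc(OC)c2O)c1O
F3 | step 2 | O-benzyl-5-bromodihydrocapsaicin, N-[4-(benzyloxy)-3-bromo-5-methoxybenzyl]-8-methylnonanamide | COc1cc(CNC(=O)CCCCCCC(C)C)cc(Br)c1OCc2ccccc2
F4 | step 2 | 5-(2-hydroxy-3-methoxyphenyl)-O-benzyldihydrocapsaicin | COc1cccc(-c2cc(CNC(=O)CCCCCCC(C)C)cc(OC)c2OCc3ccccc3)c1O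
F5 | step 1 | 5-(2-hydroxy-3-methoxyphenyl)vanillin, 2',6-dihydroxy-3',5-dimethoxybiphenyl-3-carbaldehyde | COc1cccc(-c2cc(C=O)cc(OC)c2O)c1O
F6 | step 1 | 5-(2-hydroxy-3-methoxyphenyl)vanillin (E)-oxime | COc1cccc(-c2cc(/C=N/O)cc(OC)c2O)c1O
F7 | step 1 | 5-(2-hydroxy-3-methoxyphenyl)vanillylamine | COc1cccc(-c2cc(CN)cc(OC)c2O)c1O
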